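The chroman is cut at the two bonds that tie its pyran ring to ring A, C4–C4a and O1–C8a. Both form in one operation when an aryne spanning C4a and C8a adds across the C=O bond of a 2-arylacrolein: the benzoxete opens to an ortho-quinone methide, and oxa-6π ring closure moves the oxygen from C4 to C2 to give the isoflav-3-ene. The step exploits the C5 methoxy group of ring A, which polarises the aryne so that oxygen goes to C8a and carbon to C4a. The precursors are a 2-silylaryl triflate and the enal; asymmetric hydrogenation then sets C3, and the prenyl group enters last by directed metalation at C3′.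

Key step: step 7

Remark: chroman numbering is used throughout (O1, C2, C3, C4, C4a to C8a; ring B primed). The stereocentre of the given SMILES is C3 with R configuration. The sense of induction of the catalyst in step 8 is to be established in a pilot run and the ligand antipode chosen so that the 3R product results.

Step 1
Reactants: 1 5-bromovanillin (3-bromo-4-hydroxy-5-methoxybenzaldehyde)
Product: 2 2-bromo-6-methoxybenzene-1,4-diol
Conditions: 30% aq. H2O2, NaOH, H2O–THF, 0 °C → rt; then aq. HCl, Na2S2O4
Reagents that add atoms: hydrogen peroxide, OO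
Why: Dakin oxidation, in which the para-phenoxide drives aryl migration in the hydroperoxide adduct and hydrolysis of the aryl formate leaves the new hydroxyl at the future C7.

Step 2
Reactants: 2 2-bromo-6-methoxybenzene-1,4-diol
Product: 6 4-hydroxy-2-methoxy-6-(trimethylsilyl)phenyl trifluoromethanesulfonate, via bis(trimethylsilyl) ether 3 (not isolated), via lithium phenoxide 4 (not isolated), via silyl ether triflate 5 (not isolated)
Conditions: HMDS, THF, reflux, then evaporation; n-BuLi, THF, −78 °C; Tf2O, −78 °C → rt; aq. citric acid, MeOH, rt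
Reagents that add atoms: hexamethyldisilazane, C[Si](C)(C)N[Si](C)(C)C; trifluoromethanesulfonic anhydride, O=S(=O)(OS(=O)(=O)C(F)(F)F)C(F)(F)F
Why: Bromine–lithium exchange triggers a 1,3 O→C silyl shift (retro-Brook rearrangement) only at the oxygen next to bromine, so triflation of the resulting phenoxide differentiates the two hydroxyls without selective protection, and mild acid then cleaves the remaining aryl silyl ether while the C–Si bond stays.

Step 3
Reactants: 6 4-hydroxy-2-methoxy-6-(trimethylsilyl)phenyl trifluoromethanesulfonate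
Product: 7 4-(benzyloxy)-2-methoxy-6-(trimethylsilyl)phenyl trifluoromethanesulfonate
Conditions: BnBr, K2CO3, acetone, rt
Reagents that add atoms: benzyl bromide, BrCc1ccccc1
Why: Williamson etherification of the only free phenol, which the silyl triflate unit should tolerate because no fluoride is present.

Step 4
Reactants: 8 2-bromo-5-methoxyphenol
Product: 9 1-bromo-4-methoxy-2-(methoxymethoxy)benzene
Conditions: MOMCl, iPr2NEt, CH2Cl2, 0 °C → rt
Reagents that add atoms: chloromethyl methyl ether, COCCl
Why: O-alkylation to the methoxymethyl acetal, which masks the phenol from the aryne in step 7 and later serves as the directing group in step 10.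

Step 5
Reactants: 9 1-bromo-4-methoxy-2-(methoxymethoxy)benzene; 10 propargyl alcohol
Product: 12 2-[4-methoxy-2-(methoxymethoxy)phenyl]prop-2-en-1-ol, via aryl Grignard reagent 11 (not isolated)
Conditions: Mg, THF, rt → 40 °C; then 10 pre-treated with iPrMgCl (1 equiv), CuI (copper iodide, 10 mol %), THF–toluene, 0 °C → rt; aq. NH4Cl
Reagents that add atoms: none
Why: Copper-catalysed anti-carbomagnesiation of the propargylic magnesium alkoxide places the aryl group on the internal alkyne carbon through chelation by the alkoxide, and protonolysis on work-up gives the 2-arylallyl alcohol.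

Step 6
Reactants: 12 2-[4-methoxy-2-(methoxymethoxy)phenyl]prop-2-en-1-ol
Product: 13 2-[4-methoxy-2-(methoxymethoxy)phenyl]prop-2-enal
Conditions: MnO2 (excess), CH2Cl2, rt; used at once
Reagents that add atoms: none
Why: Allylic oxidation with MnO2 is chemoselective for the allylic alcohol and gives the sensitive 2-arylacrolein under neutral conditions.

Step 7
Reactants: 7 4-(benzyloxy)-2-methoxy-6-(trimethylsilyl)phenyl trifluoromethanesulfonate; 13 2-[4-methoxy-2-(methoxymethoxy)phenyl]prop-2-enal
Product: 17 7-(benzyloxy)-5-methoxy-3-[4-methoxy-2-(methoxymethoxy)phenyl]-2H-chromene, via aryne 14 (not isolated), via benzoxete 15 (not isolated), via ortho-quinone methide 16 (not isolated)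
Conditions: CsF (3 equiv), MeCN, rt; 7 in excess, added slowly
Reagents that add atoms: none
Why: Fluoride-induced 1,2-elimination from 7 gives aryne 14, whose triple bond spans C4a and C8a; the aldehyde oxygen of 13 adds to C8a, the aryne carbon remote from the C5 methoxy group, and the aryl anion that develops at C4a closes onto the carbonyl carbon, a stepwise formal [2+2] closure of the four-membered benzoxete 15 that makes the C4–C4a and O1–C8a bonds. Thermal 4π electrocyclic opening of 15 breaks the O–C4 bond to give ortho-quinone methide 16, and thermal disrotatory oxa-6π electrocyclisation of its 1-oxatriene closes the pyran ring by joining O1 to the former enal β-carbon, now C2, with rearomatisation of ring A as the driving force. The closest known reaction type is the annulation of arynes with α,β-unsaturated aldehydes to 2H-chromenes. No stereocentre is formed, since C3 leaves the step as an sp2 carbon and is set in step 8. The step needs regioselectivity (oxygen to C8a, carbon to C4a), which the inductively withdrawing C5 methoxy group next to C4a secures, and chemoselectivity for carbonyl addition over aryne capture by the styrene unit or by a second aryne, which the nucleophilic aldehyde oxygen and the fast intramolecular ring closure of 16 should secure.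

Step 8
Reactants: 17 7-(benzyloxy)-5-methoxy-3-[4-methoxy-2-(methoxymethoxy)phenyl]-2H-chromene
Product: 18 (3R)-7-(benzyloxy)-5-methoxy-3-[4-methoxy-2-(methoxymethoxy)phenyl]chromane
Conditions: [Ir(cod)((S)-tBu-PHOX)]BArF (2 mol %), H2 (50 bar), CH2Cl2, rt
Reagents that add atoms: none
Why: Iridium-catalysed asymmetric hydrogenation of a trisubstituted aryl alkene with a chiral phosphine–oxazoline ligand delivers H2 to one face of C3=C4 under catalyst control and so sets C3 as R, while the benzyl and acetal groups should stay untouched.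

Step 9
Reactants: 18 (3R)-7-(benzyloxy)-5-methoxy-3-[4-methoxy-2-(methoxymethoxy)phenyl]chromane
Product: 19 (3R)-5-methoxy-3-[4-methoxy-2-(methoxymethoxy)phenyl]chroman-7-ol
Conditions: H2 (1 atm), 10% Pd/C, EtOAc, rt
Reagents that add atoms: none
Why: Hydrogenolysis of the benzyl ether under neutral conditions frees the C7 phenol before the prenyl alkene is present and leaves the acetal and the C3 stereocentre unchanged.

Step 10
Reactants: 19 (3R)-5-methoxy-3-[4-methoxy-2-(methoxymethoxy)phenyl]chroman-7-ol; 20 prenyl bromide (1-bromo-3-methylbut-2-ene)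
Product: 23 (3R)-5-methoxy-3-[4-methoxy-2-(methoxymethoxy)-3-(3-methylbut-2-en-1-yl)phenyl]chroman-7-ol, via dilithio species 21 (not isolated), via arylcopper phenoxide 22 (not isolated)
Conditions: n-BuLi (2.3 equiv), TMEDA, THF, −78 → 0 °C; CuBr·SMe2 (1.2 equiv), −78 °C; 20, −78 °C → rt; aq. NH4Cl
Reagents that add atoms: none
Why: Directed ortho-metalation, in which the first equivalent of base forms the C7 phenoxide that deactivates ring A and the second removes the C3′ hydrogen flanked by the methoxymethoxy and methoxy groups, followed by transmetalation to copper and SN2 allylation to the linear prenyl arene without touching C3.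

Step 11
Reactants: 23 (3R)-5-methoxy-3-[4-methoxy-2-(methoxymethoxy)-3-(3-methylbut-2-en-1-yl)phenyl]chroman-7-ol
Product: 24 (3R)-3-[2-hydroxy-4-methoxy-3-(3-methylbut-2-en-1-yl)phenyl]-5-methoxychroman-7-ol
Conditions: conc. HCl (cat.), MeOH, rt → 40 °C
Reagents that add atoms: none
Why: Acid-catalysed methanolysis of the methoxymethyl acetal frees the C2′ phenol under conditions mild enough that cyclisation of this phenol onto the neighbouring prenyl group should not compete.

Compound list
1 | 5-bromovanillin (3-bromo-4-hydroxy-5-methoxybenzaldehyde) | COc1cc(C=O)cc(Br)c1O | starting material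
2 | 2-bromo-6-methoxybenzene-1,4-diol | COc1cc(O)cc(Br)c1O | intermediate
3 | 2-bromo-6-methoxy-1,4-bis(trimethylsilyloxy)benzene | COc1cc(O[Si](C)(C)C)cc(Br)c1O[Si](C)(C)C | intermediate
4 | lithium 2-methoxy-6-(trimethylsilyl)-4-(trimethylsilyloxy)phenoxide | COc1cc(O[Si](C)(C)C)cc([Si](C)(C)C)c1[O-].[Li+] | intermediate
5 | 2-methoxy-6-(trimethylsilyl)-4-(trimethylsilyloxy)phenyl trifluoromethanesulfonate | COc1cc(O[Si](C)(C)C)cc([Si](C)(C)C)c1OS(=O)(=O)C(F)(F)F | intermediate
6 | 4-hydroxy-2-methoxy-6-(trimethylsilyl)phenyl trifluoromethanesulfonate | COc1cc(O)cc([Si](C)(C)C)c1OS(=O)(=O)C(F)(F)F | intermediate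
7 | 4-(benzyloxy)-2-methoxy-6-(trimethylsilyl)phenyl trifluoromethanesulfonate | COc1cc(OCc2ccccc2)cc([Si](C)(C)C)c1OS(=O)(=O)C(F)(F)F | intermediate
8 | 2-bromo-5-methoxyphenol | COc1ccc(Br)c(O)c1 | starting material
9 | 1-bromo-4-methoxy-2-(methoxymethoxy)benzene | COCOc1cc(OC)ccc1Br | intermediate
10 | propargyl alcohol (prop-2-yn-1-ol) | C#CCO | starting material
11 | [4-methoxy-2-(methoxymethoxy)phenyl]magnesium bromide | COCOc1cc(OC)ccc1[Mg]Br | intermediate
12 | 2-[4-methoxy-2-(methoxymethoxy)phenyl]prop-2-en-1-ol | C=C(CO)c1ccc(OC)cc1OCOC | intermediate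
13 | 2-[4-methoxy-2-(methoxymethoxy)phenyl]prop-2-enal | C=C(C=O)c1ccc(OC)cc1OCOC | intermediate
14 | 5-(benzyloxy)-3-methoxybenzyne (5-(benzyloxy)-3-methoxy-1,2-didehydrobenzene) | COC1=CC(OCc2ccccc2)=CC#C1 | intermediate
15 | 5-(benzyloxy)-3-methoxy-2-{1-[4-methoxy-2-(methoxymethoxy)phenyl]ethenyl}-2H-benzo[b]oxete | COc1cc(OCc2ccccc2)cc2OC(C(=C)c3ccc(OC)cc3OCOC)c12 | intermediate
16 | 3-(benzyloxy)-5-methoxy-6-{2-[4-methoxy-2-(methoxymethoxy)phenyl]prop-2-en-1-ylidene}cyclohexa-2,4-dien-1-one | COC1=CC(OCc2ccccc2)=CC(=O)C1=CC(=C)c1ccc(OC)cc1OCOC | intermediate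
17 | 7-(benzyloxy)-5-methoxy-3-[4-methoxy-2-(methoxymethoxy)phenyl]-2H-chromene | COc1cc(OCc2ccccc2)cc2OCC(c3ccc(OC)cc3OCOC)=Cc12 | intermediate
18 | (3R)-7-(benzyloxy)-5-methoxy-3-[4-methoxy-2-(methoxymethoxy)phenyl]chromane | COc1cc(OCc3ccccc3)cc2c1C[C@H](c1ccc(OC)cc1OCOC)CO2 | intermediate
19 | (3R)-5-methoxy-3-[4-methoxy-2-(methoxymethoxy)phenyl]chroman-7-ol | COc1cc(O)cc2c1C[C@H](c1ccc(OC)cc1OCOC)CO2 | intermediate
20 | prenyl bromide (1-bromo-3-methylbut-2-ene) | CC(C)=CCBr | starting material
21 | C3′-lithiated lithium C7-phenoxide of 19 | COc1cc([O-])cc2c1C[C@H](c1ccc(OC)c([Li])c1OCOC)CO2.[Li+] | intermediate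
22 | C3′-arylcopper lithium C7-phenoxide of 19 | COc1cc([O-])cc2c1C[C@H](c1ccc(OC)c([Cu])c1OCOC)CO2.[Li+] | intermediate
23 | (3R)-5-methoxy-3-[4-methoxy-2-(methoxymethoxy)-3-(3-methylbut-2-en-1-yl)phenyl]chroman-7-ol | COc1cc(O)cc2c1C[C@H](c1ccc(OC)c(CC=C(C)C)c1OCOC)CO2 | intermediate
24 | (3R)-3-[2-hydroxy-4-methoxy-3-(3-methylbut-2-en-1-yl)phenyl]-5-methoxychroman-7-ol | COc1cc(O)cc2c1C[C@H](c1ccc(OC)c(CC=C(C)C)c1O)CO2 | target

Total step count: 11
Longest linear sequence: 8 steps (steps 1, 2, 3, 7, 8, 9, 10, 11; the branch through steps 4, 5, 6 is equally long)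

Steps most likely to fail

Step 7. The enal may be consumed by fluoride-initiated oligomerisation, or the aryne may be diverted into cycloaddition at the styrene unit or into capture of the quinone methide by a second aryne. The fallback sets out from 7, with 12 as partner, and comes back at 17. It keeps an aryne insertion for the two bonds to ring A but uses a carbonyl partner that cannot polymerise. Aryne 14 from 7 (CsF, DMF, rt) adds across the C=O bond of N,N-dimethylformamide to the aminal 5-(benzyloxy)-3-methoxy-N,N-dimethyl-2H-benzo[b]oxet-2-amine F1, which aqueous work-up hydrolyses to 4-(benzyloxy)-2-hydroxy-6-methoxybenzaldehyde F2. Mitsunobu etherification of F2 with 12 (PPh3, DIAD, THF) should give 4-(benzyloxy)-2-methoxy-6-({2-[4-methoxy-2-(methoxymethoxy)phenyl]prop-2-en-1-yl}oxy)benzaldehyde F3. Wittig methylenation (Ph3PCH3Br, KOtBu, THF) then gives 5-(benzyloxy)-2-ethenyl-1-methoxy-3-({2-[4-methoxy-2-(methoxymethoxy)phenyl]prop-2-en-1-yl}oxy)benzene F4. Ring-closing metathesis of F4 (second-generation Grubbs catalyst RuCl2(=CHPh)(PCy3)(SIMes), toluene, 80 °C) closes the C3=C4 bond and returns 17.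

Step 8. The ortho methoxymethoxy group on ring B may slow the hydrogenation or erode facial selectivity, and the acidic iridium hydride may cleave the acetal. The fallback sets out from 17 and comes back at 19. Hydrogenation over Pd/C (H2, 1 atm, EtOAc–EtOH) reduces the C3=C4 bond and cleaves the benzyl ether in one operation to racemic 5-methoxy-3-[4-methoxy-2-(methoxymethoxy)phenyl]chroman-7-ol F5. Preparative supercritical-fluid chromatography on a polysaccharide chiral stationary phase then separates the enantiomers, and the 3R enantiomer is 19.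

Step 10. Metalation may stray to ring A, the phenoxide may be O-prenylated, or allylic transposition may give the branched isomer. The fallback sets out from 19 and comes back at 24, replacing the metalation by an aromatic Claisen rearrangement.
- Silylation (TIPSCl, imidazole, DMF) gives (3R)-5-methoxy-3-[4-methoxy-2-(methoxymethoxy)phenyl]-7-(triisopropylsilyloxy)chromane F6.
- Acid methanolysis (cat. HCl, MeOH, rt) removes the acetal to give 5-methoxy-2-[(3R)-5-methoxy-7-(triisopropylsilyloxy)chroman-3-yl]phenol F7.
- Palladium-catalysed O-allylation (Pd(PPh3)4, 2-methylbut-3-en-2-yl methyl carbonate, THF, 0 °C) gives (3R)-5-methoxy-3-[4-methoxy-2-(2-methylbut-3-en-2-yloxy)phenyl]-7-(triisopropylsilyloxy)chromane F8.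
- Claisen rearrangement (Eu(fod)3, CHCl3, 60 °C) moves the allyl unit to the only free ortho position, C3′, with allylic inversion, and gives 3-methoxy-6-[(3R)-5-methoxy-7-(triisopropylsilyloxy)chroman-3-yl]-2-(3-methylbut-2-en-1-yl)phenol F9.
- Desilylation (TBAF, THF, 0 °C) gives 24.

Further compounds
F1 | step 7 | 5-(benzyloxy)-3-methoxy-N,N-dimethyl-2H-benzo[b]oxet-2-amine | COc1cc(OCc2ccccc2)cc2OC(N(C)C)c12
F2 | step 7 | 4-(benzyloxy)-2-hydroxy-6-methoxybenzaldehyde | COc1cc(OCc2ccccc2)cc(O)c1C=O
F3 | step 7 | 4-(benzyloxy)-2-methoxy-6-({2-[4-methoxy-2-(methoxymethoxy)phenyl]prop-2-en-1-yl}oxy)benzaldehyde | COc1cc(OCc2ccccc2)cc(OCC(=C)c2ccc(OC)cc2OCOC)c1C=O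
F4 | step 7 | 5-(benzyloxy)-2-ethenyl-1-methoxy-3-({2-[4-methoxy-2-(methoxymethoxy)phenyl]prop-2-en-1-yl}oxy)benzene | COc1cc(OCc2ccccc2)cc(OCC(=C)c2ccc(OC)cc2OCOC)c1C=C
F5 | step 8 | racemic 5-methoxy-3-[4-methoxy-2-(methoxymethoxy)phenyl]chroman-7-ol | COc1cc(O)cc2c1CC(c1ccc(OC)cc1OCOC)CO2
F6 | step 10 | (3R)-5-methoxy-3-[4-methoxy-2-(methoxymethoxy)phenyl]-7-(triisopropylsilyloxy)chromane | COc1cc(O[Si](C(C)C)(C(C)C)C(C)C)cc2c1C[C@H](c1ccc(OC)cc1OCOC)CO2
F7 | step 10 | 5-methoxy-2-[(3R)-5-methoxy-7-(triisopropylsilyloxy)chroman-3-yl]phenol | COc1cc(O[Si](C(C)C)(C(C)C)C(C)C)cc2c1C[C@H](c1ccc(OC)cc1O)CO2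
F8 | step 10 | (3R)-5-methoxy-3-[4-methoxy-2-(2-methylbut-3-en-2-yloxy)phenyl]-7-(triisopropylsilyloxy)chromane | COc1cc(O[Si](C(C)C)(C(C)C)C(C)C)cc2c1C[C@H](c1ccc(OC)cc1OC(C)(C)C=C)CO2
F9 | step 10 | 3-methoxy-6-[(3R)-5-methoxy-7-(triisopropylsilyloxy)chroman-3-yl]-2-(3-methylbut-2-en-1-yl)phenol | COc1cc(O[Si](C(C)C)(C(C)C)C(C)C)cc2c1C[C@H](c1ccc(OC)c(CC=C(C)C)c1O)CO2
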